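**Plan**

1. Target numbering: O1–O2–C3(Me, side chain)–C4–C4a(Me)–O5–C6(=O)–C7–C7a(–O1). The retrosynthesis cuts, in this order: the C7′=C8′ bond of the side chain (olefination); O1–C7a (oxa-Michael addition of the C3 hydroperoxide to a butenolide); O5–C4a (Baeyer–Villiger); C6–C7 together with C4a–C7a ([2+2] of a methyl alkyl ketene with ethoxyacetylene); C3–O2 (opening of an oxetane by H2O2).
2. Enabling feature: the lactone carbons C6, C7, C7a and C4a carry oxygen at C7a and C4a in a 1,3-relationship. They therefore map onto a four-membered 1,3-dione, whose quaternary carbon (C4a) is the α-carbon of a ketene and is not a stereocenter in the dione.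
3. Forward order: oxetane → protected C3 hydroperoxide → diazoketone → ketene → cyclobutenone (first ring) → dione → hydroxy ketone → γ-lactone by oxygen insertion → butenolide → 1,2-dioxane (last ring) → diene side chain.
4. Stereochemistry: C3 comes from a catalytic asymmetric ylide synthesis of the oxetane (R) followed by invertive opening with H2O2 (S). C4a comes from a catalyst-controlled reduction that desymmetrises the dione and is carried through the Baeyer–Villiger step with retention. C7a follows from the obligatory cis ring fusion in the oxa-Michael closure. The E,E-diene comes from an E-selective phosphonate olefination.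

Key step: step 6

Assumption: the (R)-binaphthoxide lanthanum/lithium catalyst is taken as the enantiomer that leads to the (2R)-oxetane; if its sense is the opposite, the (S)-catalyst is used and nothing else changes.

**Route**

Step 1
Reactants: 1 dec-9-en-2-one
Product: 3 (2R)-2-methyl-2-(oct-7-en-1-yl)oxetane, via epoxide 2 (not isolated)
Conditions: Me2S(O)=CH2 (salt-free THF solution, 1.2 equiv), LaLi3[(R)-1,1′-binaphthalene-2,2′-diolate]3 (5 mol %), tris(2,4,6-trimethoxyphenyl)phosphine oxide (5 mol %), 5 Å molecular sieves, THF, rt; then Me2S(O)=CH2 (1.0 equiv) and more catalyst (15 mol %), 45 °C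
Reagents that add atoms: dimethylsulfoxonium methylide, [CH2-][S+](C)(C)=O
Why: A catalytic asymmetric Corey–Chaykovsky epoxidation of the methyl ketone, followed in the same pot by ylide ring expansion of the 2,2-disubstituted epoxide (attack at its CH2 terminus, then 4-exo-tet closure by the tertiary alkoxide), should give the oxetane; the chiral catalyst selects the ketone face (methyl against n-alkyl), the partly resolving second stage should raise the enantiomeric purity, and the C–O bond of the new stereocenter is never broken.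

Step 2
Reactants: 3 (2R)-2-methyl-2-(oct-7-en-1-yl)oxetane
Product: 4 (3S)-3-hydroperoxy-3-methylundec-10-en-1-ol
Conditions: anhydrous H2O2 in Et2O (excess), Me3SiOTf (0.2 equiv), −78 to 0 °C
Reagents that add atoms: hydrogen peroxide, OO
Why: Lewis-acid-activated oxetanes are opened by hydrogen peroxide at the more substituted carbon in an SN2-like manner (oxetane perhydrolysis), so the tertiary center should be inverted from R to S while the primary alcohol is released and the terminal alkene is left alone.

Step 3
Reactants: 4 (3S)-3-hydroperoxy-3-methylundec-10-en-1-ol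
Product: 5 (3S)-3-[(2-methoxypropan-2-yl)peroxy]-3-methylundec-10-en-1-ol
Conditions: 2-methoxypropene (1.05 equiv), pyridinium p-toluenesulfonate (2 mol %), CH2Cl2, −20 °C
Reagents that add atoms: 2-methoxypropene, COC(C)=C
Why: In this acid-catalysed peroxyketalisation (addition of ROOH to an enol ether) the more acidic, α-effect-activated hydroperoxide should react ahead of the primary alcohol when only one equivalent of enol ether is offered.

Step 4
Reactants: 5 (3S)-3-[(2-methoxypropan-2-yl)peroxy]-3-methylundec-10-en-1-ol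
Product: 7 (3S)-3-[(2-methoxypropan-2-yl)peroxy]-3-methylundec-10-enoic acid, via aldehyde 6 (not isolated)
Conditions: 2,2,6,6-tetramethylpiperidin-1-oxyl (7 mol %), NaOCl (2 mol %), NaClO2 (2 equiv), MeCN/phosphate buffer pH 6.7, 35 °C; acid extracted at pH 4 and used at once
Reagents that add atoms: sodium chlorite, [Na+].[O-]Cl=O
Why: The nitroxyl/bleach-catalysed chlorite oxidation of a primary alcohol to the acid runs near neutral pH, which should spare the acid-labile peroxyketal, the O–O bond and the terminal alkene.

Step 5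
Reactants: 7 (3S)-3-[(2-methoxypropan-2-yl)peroxy]-3-methylundec-10-enoic acid
Product: 9 (5S)-2-diazo-5-[(2-methoxypropan-2-yl)peroxy]-5-methyltridec-12-en-3-one, via mixed anhydride 8 (not isolated)
Conditions: iBuOCOCl, N-methylmorpholine, THF, −20 °C; then CH3CHN2 in Et2O (3 equiv), −20 to 0 °C
Reagents that add atoms: diazoethane, CC=[N+]=[N-]
Why: Acylation of diazoethane by a mixed carbonic anhydride (the first half of an Arndt–Eistert homologation) should give the 2-diazo-3-ketone without any acid, and the diazo carbon with its methyl group is the future C4a with its methyl group.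

Step 6
Reactants: 9 (5S)-2-diazo-5-[(2-methoxypropan-2-yl)peroxy]-5-methyltridec-12-en-3-one, 10 ethoxyacetylene
Product: 12 3-ethoxy-4-{(2S)-2-[(2-methoxypropan-2-yl)peroxy]-2-methyldec-9-en-1-yl}-4-methylcyclobut-2-en-1-one (both C4 epimers), via ketene 11 (not isolated)
Conditions: hν (390 nm LED), 10 (5 equiv), CH2Cl2 (0.02 M), 20 °C
Reagents that add atoms: none
Why: Light at 390 nm excites the diazoketone, N2 leaves and the CH2 group shifts to the diazo carbon (Wolff rearrangement), so that this carbon with its methyl group becomes the α-carbon (future C4a) and the old acyl carbon becomes the C=O carbon (future C6) of the methyl alkyl ketene 11. The ketene is trapped as it forms by ethoxyacetylene in a thermal [2+2] cycloaddition, the closest known reaction type being the ketene–alkoxyalkyne route to 3-alkoxycyclobutenones as it is run on photochemically made ketenes in alkyne–ketene benzannulations. The four-membered ring closes in a concerted but asynchronous [π2s+π2a] manner in which C6–C7 bonding (electrophilic ketene carbon, nucleophilic CH terminus of the ynol ether) runs ahead of C4a–C7a bonding. The only new stereocenter, C4a, has no controlling element here and both epimers should form; this is accepted because step 7 turns C4a into a non-stereogenic carbon and step 8 then sets it under catalyst control. The step needs head-to-tail regioselectivity, which the polarisation of the ynol ether against the ketene C=O carbon secures, and it needs trapping to outrun ketene dimerisation and a 1,2-hydride shift of any free keto-carbene, which high dilution, excess alkyne and the concerted photochemical shift should secure. The peroxyketal, the O–O bond and the terminal alkene do not absorb at this wavelength and are poor partners for the ketene next to the electron-rich alkyne.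

Step 7
Reactants: 12 3-ethoxy-4-{(2S)-2-[(2-methoxypropan-2-yl)peroxy]-2-methyldec-9-en-1-yl}-4-methylcyclobut-2-en-1-one
Product: 14 2-{(2S)-2-[(2-methoxypropan-2-yl)peroxy]-2-methyldec-9-en-1-yl}-2-methylcyclobutane-1,3-dione, via lithium enolate 13 (not isolated)
Conditions: LiOH (1.5 equiv), THF/H2O, 0 °C; then cold 0.5 M HCl to pH 3, fast extraction
Reagents that add atoms: lithium hydroxide, [Li+].[OH-]
Why: Conjugate addition–elimination of hydroxide at the ethoxy-bearing carbon (vinylogous ester saponification) should give the dione enolate, which resists ring opening, and on protonation both epimers of 12 converge on one dione in which the quaternary carbon carries two identical carbonyl arms and is no longer a stereocenter.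

Step 8
Reactants: 14 2-{(2S)-2-[(2-methoxypropan-2-yl)peroxy]-2-methyldec-9-en-1-yl}-2-methylcyclobutane-1,3-dione
Product: 16 (2S,3S)-3-hydroxy-2-{(2S)-2-[(2-methoxypropan-2-yl)peroxy]-2-methyldec-9-en-1-yl}-2-methylcyclobutan-1-one, via catechol borate 15 (not isolated)
Conditions: (R)-1-methyl-3,3-diphenyltetrahydro-1H,3H-pyrrolo[1,2-c][1,3,2]oxazaborole (0.2 equiv), catecholborane (1.5 equiv), toluene, −78 °C; pH 7 buffer
Reagents that add atoms: none
Why: In this Corey–Bakshi–Shibata reduction, used to desymmetrise a 2,2-disubstituted cyclic 1,3-diketone, the (R)-oxazaborolidine should give the S carbinol (quaternary carbon as the large group) and hydride entry from the methyl face, anti to the bulky peroxy-alkyl arm, then decides which carbonyl reacts, so the quaternary carbon should become S; attack from the other face gives a cis/trans diastereomer that chromatography removes.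

Step 9
Reactants: 16 (2S,3S)-3-hydroxy-2-{(2S)-2-[(2-methoxypropan-2-yl)peroxy]-2-methyldec-9-en-1-yl}-2-methylcyclobutan-1-one
Product: 17 (4S,5S)-4-hydroxy-5-{(2S)-2-[(2-methoxypropan-2-yl)peroxy]-2-methyldec-9-en-1-yl}-5-methyloxolan-2-one
Conditions: 3-chloroperbenzoic acid (1.1 equiv), NaHCO3 (buffer), CH2Cl2, 0 °C
Reagents that add atoms: 3-chloroperbenzoic acid, OOC(=O)c1cccc(Cl)c1
Why: In this Baeyer–Villiger oxidation the quaternary α-carbon should migrate in preference to CH2 and with retention, so its S configuration becomes that of the lactone C–O carbon (C4a), and the strained ketone should react well before the terminal alkene is epoxidised.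

Step 10
Reactants: 17 (4S,5S)-4-hydroxy-5-{(2S)-2-[(2-methoxypropan-2-yl)peroxy]-2-methyldec-9-en-1-yl}-5-methyloxolan-2-one
Product: 19 (5S)-5-{(2S)-2-[(2-methoxypropan-2-yl)peroxy]-2-methyldec-9-en-1-yl}-5-methylfuran-2(5H)-one, via mesylate 18 (not isolated)
Conditions: MeSO2Cl (1.5 equiv), Et3N (4 equiv), CH2Cl2, 0 °C to rt
Reagents that add atoms: none
Why: Mesylation followed by E1cB β-elimination through the lactone enolate should give the butenolide; the carbinol stereocenter is removed on purpose and the quaternary center is untouched.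

Step 11
Reactants: 19 (5S)-5-{(2S)-2-[(2-methoxypropan-2-yl)peroxy]-2-methyldec-9-en-1-yl}-5-methylfuran-2(5H)-one
Product: 21 (3S,4aS,7aS)-3,4a-dimethyl-3-(oct-7-en-1-yl)tetrahydrofuro[3,2-c][1,2]dioxin-6(3H)-one, via hydroperoxide 20 (not isolated)
Conditions: AcOH/THF/H2O (4:2:1), rt; concentrate; then Et2NH (0.3 equiv), CF3CH2OH, rt
Reagents that add atoms: none
Why: Aqueous acetic acid should hydrolyse the peroxyketal and the amine then promotes an intramolecular oxa-Michael addition (6-exo-trig) of the hydroperoxide to the butenolide; a six–five fusion formed across the butenolide can only be cis, so C7a (S) is set by C4a.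

Step 12
Reactants: 21 (3S,4aS,7aS)-3,4a-dimethyl-3-(oct-7-en-1-yl)tetrahydrofuro[3,2-c][1,2]dioxin-6(3H)-one
Product: 23 7-[(3S,4aS,7aS)-3,4a-dimethyl-6-oxohexahydrofuro[3,2-c][1,2]dioxin-3-yl]heptanal, via ozonide 22 (not isolated)
Conditions: O3, CH2Cl2, −78 °C; then Me2S, −78 °C to rt
Reagents that add atoms: ozone, [O-][O+]=O
Why: Ozonolysis with reductive work-up should cleave the only C=C bond to the aldehyde, since the dialkyl peroxide and the lactone are inert to ozone and to dimethyl sulfide.

Step 13
Reactants: 23 7-[(3S,4aS,7aS)-3,4a-dimethyl-6-oxohexahydrofuro[3,2-c][1,2]dioxin-3-yl]heptanal, 24 diethyl [(2E)-3-phenylprop-2-en-1-yl]phosphonate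
Product: 26 plakortolide R, via lithiated phosphonate 25 (not isolated)
Conditions: 24 (1.2 equiv), LiN(SiMe3)2 (1.15 equiv), THF, −78 °C; then 23, −78 to 0 °C
Reagents that add atoms: none
Why: The Horner–Wadsworth–Emmons olefination with an allylic phosphonate anion should form the new disubstituted double bond with E geometry while the styryl bond keeps its E geometry, and low temperature without excess base should keep the β-peroxy lactone from opening.

**Compound list**

1 | dec-9-en-2-one | CC(=O)CCCCCCC=C | starting material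
2 | (2R)-2-methyl-2-(oct-7-en-1-yl)oxirane | C[C@@]1(CCCCCCC=C)CO1 | intermediate
3 | (2R)-2-methyl-2-(oct-7-en-1-yl)oxetane | C[C@@]1(CCCCCCC=C)CCO1 | intermediate
4 | (3S)-3-hydroperoxy-3-methylundec-10-en-1-ol | OCC[C@@](C)(OO)CCCCCCC=C | intermediate
5 | (3S)-3-[(2-methoxypropan-2-yl)peroxy]-3-methylundec-10-en-1-ol | OCC[C@@](C)(OOC(C)(C)OC)CCCCCCC=C | intermediate
6 | (3S)-3-[(2-methoxypropan-2-yl)peroxy]-3-methylundec-10-enal | O=CC[C@@](C)(OOC(C)(C)OC)CCCCCCC=C | intermediate
7 | (3S)-3-[(2-methoxypropan-2-yl)peroxy]-3-methylundec-10-enoic acid | OC(=O)C[C@@](C)(OOC(C)(C)OC)CCCCCCC=C | intermediate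
8 | isobutyl carbonic (3S)-3-[(2-methoxypropan-2-yl)peroxy]-3-methylundec-10-enoic anhydride | CC(C)COC(=O)OC(=O)C[C@@](C)(OOC(C)(C)OC)CCCCCCC=C | intermediate
9 | (5S)-2-diazo-5-[(2-methoxypropan-2-yl)peroxy]-5-methyltridec-12-en-3-one | CC(=[N+]=[N-])C(=O)C[C@@](C)(OOC(C)(C)OC)CCCCCCC=C | intermediate
10 | ethoxyacetylene (ethoxyethyne) | C#COCC | starting material
11 | (4S)-4-[(2-methoxypropan-2-yl)peroxy]-2,4-dimethyldodeca-1,11-dien-1-one (methyl alkyl ketene) | CC(=C=O)C[C@@](C)(OOC(C)(C)OC)CCCCCCC=C | intermediate
12 | 3-ethoxy-4-{(2S)-2-[(2-methoxypropan-2-yl)peroxy]-2-methyldec-9-en-1-yl}-4-methylcyclobut-2-en-1-one (both C4 epimers) | CCOC1=CC(=O)C1(C)C[C@@](C)(OOC(C)(C)OC)CCCCCCC=C | intermediate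
13 | lithium 4-{(2S)-2-[(2-methoxypropan-2-yl)peroxy]-2-methyldec-9-en-1-yl}-4-methyl-3-oxocyclobut-1-en-1-olate | [Li+].[O-]C1=CC(=O)C1(C)C[C@@](C)(OOC(C)(C)OC)CCCCCCC=C | intermediate
14 | 2-{(2S)-2-[(2-methoxypropan-2-yl)peroxy]-2-methyldec-9-en-1-yl}-2-methylcyclobutane-1,3-dione | O=C1CC(=O)C1(C)C[C@@](C)(OOC(C)(C)OC)CCCCCCC=C | intermediate
15 | catechol borate ester of 16 (O-bound 1,3,2-benzodioxaborol-2-yl) | O=C1C[C@H](OB2Oc3ccccc3O2)[C@]1(C)C[C@@](C)(OOC(C)(C)OC)CCCCCCC=C | intermediate
16 | (2S,3S)-3-hydroxy-2-{(2S)-2-[(2-methoxypropan-2-yl)peroxy]-2-methyldec-9-en-1-yl}-2-methylcyclobutan-1-one | O=C1C[C@H](O)[C@]1(C)C[C@@](C)(OOC(C)(C)OC)CCCCCCC=C | intermediate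
17 | (4S,5S)-4-hydroxy-5-{(2S)-2-[(2-methoxypropan-2-yl)peroxy]-2-methyldec-9-en-1-yl}-5-methyloxolan-2-one | O=C1C[C@H](O)[C@](C)(C[C@@](C)(OOC(C)(C)OC)CCCCCCC=C)O1 | intermediate
18 | (2S,3S)-2-{(2S)-2-[(2-methoxypropan-2-yl)peroxy]-2-methyldec-9-en-1-yl}-2-methyl-5-oxooxolan-3-yl methanesulfonate | O=C1C[C@H](OS(C)(=O)=O)[C@](C)(C[C@@](C)(OOC(C)(C)OC)CCCCCCC=C)O1 | intermediate
19 | (5S)-5-{(2S)-2-[(2-methoxypropan-2-yl)peroxy]-2-methyldec-9-en-1-yl}-5-methylfuran-2(5H)-one | O=C1C=C[C@](C)(C[C@@](C)(OOC(C)(C)OC)CCCCCCC=C)O1 | intermediate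
20 | (5S)-5-[(2S)-2-hydroperoxy-2-methyldec-9-en-1-yl]-5-methylfuran-2(5H)-one | O=C1C=C[C@](C)(C[C@@](C)(OO)CCCCCCC=C)O1 | intermediate
21 | (3S,4aS,7aS)-3,4a-dimethyl-3-(oct-7-en-1-yl)tetrahydrofuro[3,2-c][1,2]dioxin-6(3H)-one | C[C@]1(CCCCCCC=C)C[C@]2(C)OC(=O)C[C@@H]2OO1 | intermediate
22 | (3S,4aS,7aS)-3,4a-dimethyl-3-[6-(1,2,4-trioxolan-3-yl)hexyl]tetrahydrofuro[3,2-c][1,2]dioxin-6(3H)-one (ozonide) | C[C@]1(CCCCCCC3OCOO3)C[C@]2(C)OC(=O)C[C@@H]2OO1 | intermediate
23 | 7-[(3S,4aS,7aS)-3,4a-dimethyl-6-oxohexahydrofuro[3,2-c][1,2]dioxin-3-yl]heptanal | C[C@]1(CCCCCCC=O)C[C@]2(C)OC(=O)C[C@@H]2OO1 | intermediate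
24 | diethyl [(2E)-3-phenylprop-2-en-1-yl]phosphonate | CCOP(=O)(C/C=C/c1ccccc1)OCC | starting material
25 | lithium (2E)-1-(diethoxyphosphoryl)-3-phenylprop-2-en-1-ide | [Li+].CCOP(=O)([CH-]/C=C/c1ccccc1)OCC | intermediate
26 | plakortolide R: (3S,4aS,7aS)-3,4a-dimethyl-3-[(7E,9E)-10-phenyldeca-7,9-dien-1-yl]tetrahydrofuro[3,2-c][1,2]dioxin-6(3H)-one | C[C@]1(CCCCCC/C=C/C=C/c2ccccc2)C[C@]2(C)OC(=O)C[C@@H]2OO1 | target

**Step count and risks**

Total step count: 13. Longest linear sequence: 13 steps (from 1 to 26).

Steps most likely to fail: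

Step 6. The photogenerated keto-carbene may undergo a 1,2-hydride shift to an enone instead of the Wolff shift, the ketene may dimerise before it meets the alkyne, or the cyclobutenone may undergo secondary photochemical ring opening. Fallback: the fallback sets out from 9 and separates ketene formation from the cycloaddition. Silver-catalysed Wolff rearrangement in methanol (AgO2CPh, Et3N, MeOH) should give the methyl ester F1. Saponification (LiOH, THF/H2O) should give the acid F2, and 1-chloro-N,N,2-trimethylprop-1-en-1-amine in CH2Cl2 should give the acid chloride F3 without acid. Slow addition of Et3N to F3 in the presence of 10 in the dark generates ketene 11 by dehydrochlorination and should give the same cyclobutenone; the fallback comes back to the route at 12.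

Step 8. The catalyst may fail to discriminate the two carbonyl groups (enolisation of the acidic dione, weak facial bias of the methyl against the arm) or over-reduction to the diol may occur. Fallback: the fallback sets out from 14 and gives up the catalyst control in favour of a late separation. NaBH4 (MeOH/CH2Cl2, −78 °C) should give the hydroxy ketone mixture F4. 3-Chloroperbenzoic acid/NaHCO3 should give the hydroxy lactone mixture F5. MeSO2Cl/Et3N should lead through the mesylates F6 to the butenolide epimers F7. AcOH/THF/H2O should give the hydroperoxides F8, and Et2NH in CF3CH2OH should give 21 together with its (3S,4aR,7aR) diastereomer F9, from which 21 is separated by chromatography; the fallback comes back to the route at 21.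

Step 13. The phosphonate anion may deprotonate C7 and trigger retro-oxa-Michael opening of the β-peroxy lactone, or base may attack C7a–H and fragment the peroxide, before olefination is complete. Fallback: the fallback sets out from 21 and avoids base altogether, replacing steps 12 and 13 by an olefin cross-metathesis of the terminal alkene with (E)-buta-1,3-dien-1-ylbenzene. This uses the second-generation Hoveyda–Grubbs catalyst RuCl2(=CH-C6H4-2-OiPr)(H2IMes) in CH2Cl2 at 40 °C and relies on the lower reactivity of the styryl double bond. It comes back to the route at 26 and makes no new compound.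

**Further compounds**

F1 | step 6 | methyl (4S)-4-[(2-methoxypropan-2-yl)peroxy]-2,4-dimethyldodec-11-enoate (both C2 epimers) | COC(=O)C(C)C[C@@](C)(OOC(C)(C)OC)CCCCCCC=C
F2 | step 6 | (4S)-4-[(2-methoxypropan-2-yl)peroxy]-2,4-dimethyldodec-11-enoic acid (both C2 epimers) | OC(=O)C(C)C[C@@](C)(OOC(C)(C)OC)CCCCCCC=C
F3 | step 6 | (4S)-4-[(2-methoxypropan-2-yl)peroxy]-2,4-dimethyldodec-11-enoyl chloride (both C2 epimers) | ClC(=O)C(C)C[C@@](C)(OOC(C)(C)OC)CCCCCCC=C
F4 | step 8 | 3-hydroxy-2-{(2S)-2-[(2-methoxypropan-2-yl)peroxy]-2-methyldec-9-en-1-yl}-2-methylcyclobutan-1-one (mixture of ring stereoisomers) | O=C1CC(O)C1(C)C[C@@](C)(OOC(C)(C)OC)CCCCCCC=C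
F5 | step 8 | 4-hydroxy-5-{(2S)-2-[(2-methoxypropan-2-yl)peroxy]-2-methyldec-9-en-1-yl}-5-methyloxolan-2-one (mixture of ring stereoisomers) | O=C1CC(O)C(C)(C[C@@](C)(OOC(C)(C)OC)CCCCCCC=C)O1
F6 | step 8 | 2-{(2S)-2-[(2-methoxypropan-2-yl)peroxy]-2-methyldec-9-en-1-yl}-2-methyl-5-oxooxolan-3-yl methanesulfonate (mixture of ring stereoisomers) | O=C1CC(OS(C)(=O)=O)C(C)(C[C@@](C)(OOC(C)(C)OC)CCCCCCC=C)O1
F7 | step 8 | 5-{(2S)-2-[(2-methoxypropan-2-yl)peroxy]-2-methyldec-9-en-1-yl}-5-methylfuran-2(5H)-one (both C5 epimers) | O=C1C=CC(C)(C[C@@](C)(OOC(C)(C)OC)CCCCCCC=C)O1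
F8 | step 8 | 5-[(2S)-2-hydroperoxy-2-methyldec-9-en-1-yl]-5-methylfuran-2(5H)-one (both C5 epimers) | O=C1C=CC(C)(C[C@@](C)(OO)CCCCCCC=C)O1
F9 | step 8 | (3S,4aR,7aR)-3,4a-dimethyl-3-(oct-7-en-1-yl)tetrahydrofuro[3,2-c][1,2]dioxin-6(3H)-one | C[C@]1(CCCCCCC=C)C[C@@]2(C)OC(=O)C[C@H]2OO1
F0 | step 13 | none | none
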